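**Retrosynthetic overview**
1. Target 7 ⇐ 15,19-diacetate 6 (sterically selective methanolysis of the allylic acetate) ⇐ triol 5.
2. C15–O bond: [3,3] shift of the tertiary allylic acetate of 3 under divalent palladium catalysis gives 4 and fixes the 13E alkene.
3. C19–O bond (key, new): site-selective enzymatic hydroxylation of the axial 4β-methyl of (−)-sclareol 1 gives 2 and creates the C4 stereocentre.
4. No ring is formed and no C–C bond is made: rings A and B (trans-decalin) with C5, C8, C9 and C10 come intact from sclareol.

Assumption: the target is read as (13E)-19-acetoxylabd-13-ene-8α,15-diol of the normal labdane series (decalin configuration identical to (−)-sclareol), and (−)-sclareol is taken as a cheap commercial starting material.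

**Step 1**
Reactants: 1 (−)-sclareol [(13R)-labd-14-ene-8α,13-diol]
Product: 2 19-hydroxysclareol [(4S,13R)-labd-14-ene-8α,13,19-triol; the axial 4β-methyl, syn to the C10 methyl, is now CH2OH]
Conditions: new C19-selective CYP102A1 (P450 BM3) variant (iron enzyme, heme b cofactor C34H32FeN4O4), NADP+ (cat.), glucose dehydrogenase, D-glucose, air, K2HPO4/KH2PO4 buffer pH 8.0, 5% DMSO, 25 °C
Reagents that add atoms: dioxygen, O=O
Why: Proposed new method: a CYP102A1 variant re-shaped by site-saturation at pocket residues 75, 78, 82, 87, 328 and 437 (threonine 268 kept for O2 activation), starting from the ring-A-over-heme binding mode of C3-selective sclareol hydroxylases, so that the axial 4β-methyl (2.5 Å from C3 on the β-face) is the C–H nearest the iron-bound oxygen; the oxoiron porphyrin radical cation (iron formally tetravalent) abstracts a hydrogen atom from C19 and hydroxyl rebound forms the C19–O bond, and because only the axial methyl of the gem-dimethyl pair is presented, C4 becomes a stereocentre of S configuration, with the vinyl group and tertiary hydroxyls untouched; the closest known reaction types are P450-catalysed C3 hydroxylation of sclareol and sclareolide and the unselective fungal hydroxylation of the C4 methyl groups of sclareol.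

**Step 2**
Reactants: 2 19-hydroxysclareol
Product: 3 (13R)-labd-14-ene-8α,13,19-triyl triacetate
Conditions: AcCl (6 equiv), PhNMe2, CH2Cl2, 0 °C to rt
Reagents that add atoms: acetyl chloride, CC(=O)Cl
Why: O-acylation with an acyl chloride and the weak base PhNMe2 is the standard way to esterify both hindered tertiary hydroxyls of sclareol without ionising the tertiary allylic centre; the C13 acetate is the migrating group for step 3, the C8 acetate masks the hydroxyl that would otherwise cyclise onto C13 (manoyl oxide skeleton), and no stereocentre is touched.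

**Step 3**
Reactants: 3 (13R)-labd-14-ene-8α,13,19-triyl triacetate
Product: 4 (13E)-labd-13-ene-8α,15,19-triyl triacetate
Conditions: PdCl2(MeCN)2 (5 mol %), THF, rt
Reagents that add atoms: none
Why: Divalent-palladium-catalysed [3,3] sigmatropic shift of an allylic acetate (Overman-type cyclisation-induced rearrangement): the acetate carbonyl oxygen adds to the palladium-activated terminal CH2 to form the C15–O bond through a chair six-membered acetoxonium intermediate with the bulky C12 chain equatorial, and collapse gives the trisubstituted 13E alkene and the primary ester (E favoured, about 4:1 expected; the minor 13Z isomer is removed on AgNO3-impregnated silica).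

**Step 4**
Reactants: 4 (13E)-labd-13-ene-8α,15,19-triyl triacetate
Product: 5 (13E)-labd-13-ene-8α,15,19-triol
Conditions: KOH (10 equiv), MeOH/H2O 9:1, reflux
Reagents that add atoms: none
Why: Saponification by acyl–oxygen cleavage removes all three esters (heat is needed for the tertiary C8 acetate, which is why the C19 ester cannot be kept here), leaving the C8 configuration and the 13E geometry unchanged.

**Step 5**
Reactants: 5 (13E)-labd-13-ene-8α,15,19-triol
Product: 6 (13E)-8α-hydroxylabd-13-ene-15,19-diyl diacetate
Conditions: Ac2O (3 equiv), pyridine, rt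
Reagents that add atoms: acetic anhydride, CC(=O)OC(C)=O
Why: Pyridine-mediated O-acetylation (nucleophilic acyl substitution) takes both primary hydroxyls, including the neopentyl C19 one, while the hindered tertiary C8 hydroxyl is inert to Ac2O/pyridine at room temperature.

**Step 6**
Reactants: 6 (13E)-8α-hydroxylabd-13-ene-15,19-diyl diacetate
Product: 7 (13E)-8α,15-dihydroxylabd-13-en-19-yl acetate (target)
Conditions: K2CO3 (0.2 equiv), MeOH, 0 °C, stopped at consumption of 6
Reagents that add atoms: none
Why: Carbonate-catalysed transesterification (Zemplén-type methanolysis) is sterically governed, so the unhindered allylic C15 acetate is cleaved much faster than the axial neopentyl C19 acetate flanked by quaternary C4 and the syn-axial C10 methyl; any over-cleaved triol 5 is recycled through step 5.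

**Compound list**
1 | (−)-sclareol, (13R)-labd-14-ene-8α,13-diol | CC1(C)CCC[C@]2(C)[C@@H](CC[C@@](C)(O)C=C)[C@](C)(O)CC[C@@H]12 | starting material
2 | 19-hydroxysclareol, (4S,13R)-labd-14-ene-8α,13,19-triol | OC[C@@]1(C)CCC[C@]2(C)[C@@H](CC[C@@](C)(O)C=C)[C@](C)(O)CC[C@@H]12 | intermediate
3 | (13R)-labd-14-ene-8α,13,19-triyl triacetate | CC(=O)OC[C@@]1(C)CCC[C@]2(C)[C@@H](CC[C@@](C)(OC(C)=O)C=C)[C@](C)(OC(C)=O)CC[C@@H]12 | intermediate
4 | (13E)-labd-13-ene-8α,15,19-triyl triacetate | CC(=O)OC[C@@]1(C)CCC[C@]2(C)[C@@H](CC/C(C)=C/COC(C)=O)[C@](C)(OC(C)=O)CC[C@@H]12 | intermediate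
5 | (13E)-labd-13-ene-8α,15,19-triol | OC[C@@]1(C)CCC[C@]2(C)[C@@H](CC/C(C)=C/CO)[C@](C)(O)CC[C@@H]12 | intermediate
6 | (13E)-8α-hydroxylabd-13-ene-15,19-diyl diacetate | CC(=O)OC[C@@]1(C)CCC[C@]2(C)[C@@H](CC/C(C)=C/COC(C)=O)[C@](C)(O)CC[C@@H]12 | intermediate
7 | (13E)-8α,15-dihydroxylabd-13-en-19-yl acetate | CC(=O)OC[C@@]1(C)CCC[C@]2(C)[C@@H](CC/C(C)=C/CO)[C@](C)(O)CC[C@@H]12 | target

**Total step count:** 6. **Longest linear sequence:** 6 steps (fully linear from 1).

**Steps most likely to fail**

Step 1 (the new enzymatic C19 hydroxylation; risks are competing C2, C3 or C18 hydroxylation and over-oxidation of the new CH2OH). The fallback uses known chemistry, sets out from 1 and comes back at 2. It gives up catalyst-controlled selectivity: 1 is fermented on preparative scale with a wild-type ring-A-hydroxylating fungus (a Cunninghamella or Mucor strain; such cultures are known to hydroxylate sclareol at C2, C3 and the C4 methyl groups). 2 is then isolated by chromatography from its regioisomers, mainly the 18-hydroxy and 3β-hydroxy compounds. The yield will be low, but 1 is cheap and the rest of the route is unchanged. No compound outside the list is made (F0).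

Step 3 (E/Z ratio and conversion of the acetate shift). The fallback sets out from 2 and comes back at 5, replacing the oxygen shift by an olefination. Dihydroxylation of the vinyl group of 2 with OsO4 (cat.) in the presence of NaIO4 (THF/H2O) gives in the flask (13R)-labdane-8α,13,14,15,19-pentol F1. Periodate cleaves it twice to the methyl ketone 8α,19-dihydroxy-14,15-dinorlabdan-13-one F2. Horner–Wadsworth–Emmons reaction of the ketone with triethyl phosphonoacetate (NaH, THF) gives ethyl (13E)-8α,19-dihydroxylabd-13-en-15-oate F3; the E ester is easily separated from the minor Z ester on silica. Reduction with i-Bu2AlH (CH2Cl2, −78 °C) then gives triol 5.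

Step 6 (selectivity between the two primary acetates). The fallback sets out from 5 and comes back at 7, replacing selective deacylation by selective protection. The unhindered allylic hydroxyl of 5 is silylated with tert-butyldimethylsilyl chloride (1.05 equiv, imidazole, CH2Cl2, −20 °C) to give (13E)-15-(tert-butyldimethylsilyloxy)labd-13-ene-8α,19-diol F4. Acetylation (Ac2O, pyridine, rt) gives (13E)-15-(tert-butyldimethylsilyloxy)-8α-hydroxylabd-13-en-19-yl acetate F5. Desilylation with Bu4NF buffered with AcOH (THF, 0 °C) gives 7.

**Further compounds**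
F0 | step 1 | none | none
F1 | step 3 | (13R)-labdane-8α,13,14,15,19-pentol (C14 epimers, not isolated) | OC[C@@]1(C)CCC[C@]2(C)[C@@H](CC[C@@](C)(O)C(O)CO)[C@](C)(O)CC[C@@H]12
F2 | step 3 | 8α,19-dihydroxy-14,15-dinorlabdan-13-one | OC[C@@]1(C)CCC[C@]2(C)[C@@H](CCC(C)=O)[C@](C)(O)CC[C@@H]12
F3 | step 3 | ethyl (13E)-8α,19-dihydroxylabd-13-en-15-oate | OC[C@@]1(C)CCC[C@]2(C)[C@@H](CC/C(C)=C/C(=O)OCC)[C@](C)(O)CC[C@@H]12
F4 | step 6 | (13E)-15-(tert-butyldimethylsilyloxy)labd-13-ene-8α,19-diol | OC[C@@]1(C)CCC[C@]2(C)[C@@H](CC/C(C)=C/CO[Si](C)(C)C(C)(C)C)[C@](C)(O)CC[C@@H]12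
F5 | step 6 | (13E)-15-(tert-butyldimethylsilyloxy)-8α-hydroxylabd-13-en-19-yl acetate | CC(=O)OC[C@@]1(C)CCC[C@]2(C)[C@@H](CC/C(C)=C/CO[Si](C)(C)C(C)(C)C)[C@](C)(O)CC[C@@H]12
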